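**Plan**
Ring B with its free 2'-OH, its fused dimethylpyran and the C2–C3–C4 bridge is a ring-opened coumarin: O2' is the lactone oxygen and C4 the lactone carbonyl of xanthyletin, which is used intact.
Cuts: O1–C2 (oxa-Michael), then C4–C4a (aryl anion on the lactone C=O), then on ring A the C5–O bond (C–H borylation/oxidation) and C8–prenyl (aryl anion on prenyl bromide).
Forward: 3-methoxyphenol is turned by ortho-lithiation/prenylation, meta C–H oxidation and protection into a ring-A precursor with three different oxygens (O1 oxanyl, O5 methoxymethyl, O7 methyl).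
Its aryllithium opens xanthyletin to the chalcone (rings A and B joined, 2'-OH set free); ring C is closed last.
C2 (S) is set by a bifunctional cinchona thiourea in the 6-endo oxa-Michael closure; only O1 is free at that stage, so the prenyl group can only end at C8.

Key step: step 5

Assumption: xanthyletin is used as purchased (a natural linear pyranocoumarin offered by fine-chemical suppliers); the oxane acetal carbon is carried as both configurations until it is removed in step 6.

**Step 1**
Reactants: 1 3-methoxyphenol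
Product: 2 2-(3-methoxyphenoxy)oxane
Conditions: 3,4-dihydro-2H-pyran, PPTS (cat.), CH2Cl2, rt
Reagents that add atoms: 3,4-dihydro-2H-pyran, C1=COCCC1
Why: Acid-catalysed addition of the phenol to the enol ether (tetrahydropyranylation) puts on the future O1 an acetal that directs ortho-lithiation and is later the most acid-labile group in the molecule.

**Step 2**
Reactants: 2 2-(3-methoxyphenoxy)oxane; 3 prenyl bromide (1-bromo-3-methylbut-2-ene)
Product: 5 2-[3-methoxy-2-(3-methylbut-2-en-1-yl)phenoxy]oxane, via 2-lithio aryl ether 4 (not isolated)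
Conditions: n-BuLi, THF, 0 °C to rt; CuI (10 mol %), 3, −78 °C to rt
Reagents that add atoms: none
Why: Directed ortho-metalation takes the one position flanked by both the acetal and the methoxy oxygen, and copper-catalysed allylic substitution at the primary carbon of 3 places the prenyl group on the future C8 between O1 and O7.

**Step 3**
Reactants: 5 2-[3-methoxy-2-(3-methylbut-2-en-1-yl)phenoxy]oxane
Product: 7 3-methoxy-4-(3-methylbut-2-en-1-yl)-5-(oxan-2-yloxy)phenol, via aryl pinacol boronate 6 (not isolated)
Conditions: [Ir(OMe)(cod)]2 (1.5 mol %), 4,4'-di-tert-butyl-2,2'-bipyridine (3 mol %), B2pin2, THF, 65 °C; then NaOH, 30% H2O2, 0 °C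
Reagents that add atoms: bis(pinacolato)diboron, CC1(C)OB(OC1(C)C)B1OC(C)(C)C(C)(C)O1 (boron of 6); hydrogen peroxide, OO (phenol oxygen of 7)
Why: Sterically controlled iridium-catalysed aromatic C–H borylation takes the only ring C–H without an ortho substituent (the future C5), the trisubstituted prenyl alkene being expected to be inert, and basic peroxide oxidation converts C–B into C–O at the same carbon.

**Step 4**
Reactants: 7 3-methoxy-4-(3-methylbut-2-en-1-yl)-5-(oxan-2-yloxy)phenol
Product: 8 2-[3-methoxy-5-(methoxymethoxy)-2-(3-methylbut-2-en-1-yl)phenoxy]oxane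
Conditions: MOMCl, i-Pr2NEt, CH2Cl2, 0 °C to rt
Reagents that add atoms: chloromethyl methyl ether, COCCl
Why: Base-mediated O-alkylation of the phenol (Williamson-type acetal formation) gives the future O5 a methoxymethyl group that is a strong lithiation director, survives the mild removal of the oxanyl acetal and is cleaved at the end by dilute acid.

**Step 5**
Reactants: 8 2-[3-methoxy-5-(methoxymethoxy)-2-(3-methylbut-2-en-1-yl)phenoxy]oxane; 9 xanthyletin (8,8-dimethyl-2H,8H-pyrano[3,2-g]chromen-2-one)
Product: 12 (E)-3-(7-hydroxy-2,2-dimethyl-2H-chromen-6-yl)-1-[4-methoxy-6-(methoxymethoxy)-3-(3-methylbut-2-en-1-yl)-2-(oxan-2-yloxy)phenyl]prop-2-en-1-one, via ring-A aryllithium 10 (not isolated), via lithium Z-enone phenoxide 11 (not isolated)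
Conditions: n-BuLi, TMEDA, THF, 0 °C; 9, −78 °C to 0 °C; then MeOH, K2CO3, rt, dark
Reagents that add atoms: none
Why: Directed ortho-lithiation of 8 at the C–H flanked by both acetal oxygens (double chelation, preferred over the OMe/OMOM site and the benzylic CH2) gives 10, which adds 1,2 to the lactone carbonyl of 9; the lactolate collapses by expelling the ring oxygen as phenoxide, so that C4–C4a is formed and the 2'-oxygen, C2=C3 and all of ring B with its pyran arrive in one operation as the Z-enone phenoxide 11. Methanolic K2CO3 then equilibrates 11 to the E isomer through the quinone-methide enolate resonance form of the ortho-phenoxide and by reversible methoxide addition, while the masked O1 and O5 exclude any ring closure. The closest known reaction type is the addition of aryllithium and arylmagnesium reagents to coumarins, which gives 2-aryl-2H-chromen-2-ols and ring-opened 2-hydroxychalcones. No ring is closed and no stereocentre is formed in this step. The selectivities needed are 1,2- over 1,4-addition (hard aryllithium at −78 °C), single addition (the di-ortho-substituted ketone stays masked as lactolate or phenoxide and is shielded) and the lithiation site (two flanking acetals).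

**Step 6**
Reactants: 12 (E)-chalcone oxanyl ether
Product: 13 (E)-1-[2-hydroxy-4-methoxy-6-(methoxymethoxy)-3-(3-methylbut-2-en-1-yl)phenyl]-3-(7-hydroxy-2,2-dimethyl-2H-chromen-6-yl)prop-2-en-1-one
Conditions: PPTS (20 mol %), MeOH, rt, dark
Reagents that add atoms: none
Why: Pyridinium tosylate-catalysed transacetalisation to methanol removes the far more labile oxanyl acetal and leaves the methoxymethyl ether, so that O1–H is the only free ring-A phenol, while the weak acid, the E geometry and exclusion of light keep the chalcone from closing to racemic flavanone or to a flavylium ion.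

**Step 7**
Reactants: 13 (E)-2'-hydroxychalcone
Product: 14 (2S)-2-(7-hydroxy-2,2-dimethyl-2H-chromen-6-yl)-7-methoxy-5-(methoxymethoxy)-8-(3-methylbut-2-en-1-yl)-2,3-dihydro-4H-chromen-4-one
Conditions: 9-amino-9-deoxy-epi-quinidine 3,5-bis(trifluoromethyl)phenyl thiourea (10 mol %), toluene, 0 °C, dark; dilute citric acid wash
Reagents that add atoms: none
Why: Catalytic asymmetric intramolecular oxa-Michael addition (6-endo-trig) in which the quinuclidine nitrogen activates O1–H and the thiourea binds the enone carbonyl so that O1 adds to the face of C2 that gives the 2S centre, the sense being fixed by the choice between the pseudoenantiomeric epi-quinidine and epi-quinine catalysts (the latter is substituted should the first analysis indicate the 2R series), and O5 being blocked so that only the 8-prenyl isomer can form.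

**Step 8**
Reactants: 14 (2S)-5-O-methoxymethyl flavanone
Product: 15 Maackiaflavanone A, (2S)-5-hydroxy-2-(7-hydroxy-2,2-dimethyl-2H-chromen-6-yl)-7-methoxy-8-(3-methylbut-2-en-1-yl)-2,3-dihydro-4H-chromen-4-one
Conditions: HCl (1 M in MeOH), 0 °C to rt
Reagents that add atoms: none
Why: Acid-catalysed acetal exchange with methanol cleaves the 5-O-methoxymethyl ether, helped by hydrogen bonding of the freed phenol to the C4 carbonyl, under conditions expected to be too mild to ionise the C2–O1 bond or to add to the prenyl and chromene alkenes, so that the 2S centre is kept.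

**Compound list**
1 | 3-methoxyphenol | COc1cccc(O)c1 | starting material
2 | 2-(3-methoxyphenoxy)oxane | COc1cccc(OC2CCCCO2)c1 | intermediate
3 | prenyl bromide (1-bromo-3-methylbut-2-ene) | CC(C)=CCBr | starting material
4 | [2-methoxy-6-(oxan-2-yloxy)phenyl]lithium | [Li]c1c(OC)cccc1OC1CCCCO1 | intermediate
5 | 2-[3-methoxy-2-(3-methylbut-2-en-1-yl)phenoxy]oxane | COc1cccc(OC2CCCCO2)c1CC=C(C)C | intermediate
6 | 2-[3-methoxy-4-(3-methylbut-2-en-1-yl)-5-(oxan-2-yloxy)phenyl]-4,4,5,5-tetramethyl-1,3,2-dioxaborolane | COc1cc(B2OC(C)(C)C(C)(C)O2)cc(OC2CCCCO2)c1CC=C(C)C | intermediate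
7 | 3-methoxy-4-(3-methylbut-2-en-1-yl)-5-(oxan-2-yloxy)phenol | COc1cc(O)cc(OC2CCCCO2)c1CC=C(C)C | intermediate
8 | 2-[3-methoxy-5-(methoxymethoxy)-2-(3-methylbut-2-en-1-yl)phenoxy]oxane | COCOc1cc(OC)c(CC=C(C)C)c(OC2CCCCO2)c1 | intermediate
9 | xanthyletin | CC1(C)C=Cc2cc3ccc(=O)oc3cc2O1 | starting material
10 | [4-methoxy-6-(methoxymethoxy)-3-(3-methylbut-2-en-1-yl)-2-(oxan-2-yloxy)phenyl]lithium | [Li]c1c(OCOC)cc(OC)c(CC=C(C)C)c1OC1CCCCO1 | intermediate
11 | lithium (Z)-enone phenoxide (ring-opened adduct, in equilibrium with its cyclic lactolate) | [Li+].[O-]c1cc2OC(C)(C)C=Cc2cc1/C=C\C(=O)c1c(OCOC)cc(OC)c(CC=C(C)C)c1OC1CCCCO1 | intermediate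
12 | (E)-3-(7-hydroxy-2,2-dimethyl-2H-chromen-6-yl)-1-[4-methoxy-6-(methoxymethoxy)-3-(3-methylbut-2-en-1-yl)-2-(oxan-2-yloxy)phenyl]prop-2-en-1-one | Oc1cc2OC(C)(C)C=Cc2cc1/C=C/C(=O)c1c(OCOC)cc(OC)c(CC=C(C)C)c1OC1CCCCO1 | intermediate
13 | (E)-1-[2-hydroxy-4-methoxy-6-(methoxymethoxy)-3-(3-methylbut-2-en-1-yl)phenyl]-3-(7-hydroxy-2,2-dimethyl-2H-chromen-6-yl)prop-2-en-1-one | Oc1cc2OC(C)(C)C=Cc2cc1/C=C/C(=O)c1c(OCOC)cc(OC)c(CC=C(C)C)c1O | intermediate
14 | (2S)-2-(7-hydroxy-2,2-dimethyl-2H-chromen-6-yl)-7-methoxy-5-(methoxymethoxy)-8-(3-methylbut-2-en-1-yl)-2,3-dihydro-4H-chromen-4-one | COc1cc(OCOC)c2c(c1CC=C(C)C)O[C@H](c1cc3c(cc1O)OC(C)(C)C=C3)CC2=O | intermediate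
15 | Maackiaflavanone A | COc1cc(O)c2c(c1CC=C(C)C)O[C@H](c1cc3c(cc1O)OC(C)(C)C=C3)CC2=O | target

**Totals**
Total step count: 8. Longest linear sequence: 8 steps (1 to 15); xanthyletin 9 enters without prior steps.

**Steps most likely to fail**

Step 7. The catalyst may give poor facial selectivity on an enone that lacks a second activating group, and reversible ring opening under the basic catalyst may erode the enantiomeric purity. Fallback: from 13 the ring is closed without chiral control (NaOAc, EtOH, 60 °C) to the racemic 5-O-methoxymethyl flavanone F1. F1 is then resolved by asymmetric transfer hydrogenation (RuCl[(R,R)-TsDPEN](p-cymene), HCO2H/Et3N, EtOAc, rt). By the usual aryl ketone model this catalyst is expected to form the 4R alcohol and hence to consume the 2R ketone as the cis-flavan-4-ol F2. The untouched 2S ketone is 14, where the route is rejoined.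

Step 5. The aryllithium may add 1,4 or twice to the lactone, or the lactolate may fail to open cleanly. Fallback: C–C bond formation is moved to the aldehyde oxidation level. From 9, DIBAL-H (toluene, −78 °C) gives the lactol 8,8-dimethyl-2H,8H-pyrano[3,2-g]chromen-2-ol F3. F3 is deprotonated (i-PrMgCl, THF) to its open enal phenoxide and treated with 10 (made from 8 as in step 5) to give the (Z)-allylic alcohol F4. MnO2 (CH2Cl2, rt) oxidises the doubly activated carbinol to the Z-enone F5 (in equilibrium with its hemiketal), and K2CO3/MeOH isomerises F5 to 12, where the route is rejoined.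

Step 3. The iridium boryl species or the pinacolborane formed may hydroborate or isomerise the prenyl alkene, or borylation may stray next to the methoxy group. Fallback: the C–H oxidation is done before the alkene is present. From 2, the same borylation/oxidation gives, through boronate F6, the phenol F7. TIPSCl/imidazole (DMF) gives the bulky, non-directing silyl ether F8. n-BuLi then lithiates between the acetal and methoxy oxygens (aryllithium F9), and CuI/3 gives the prenyl arene F10. TBAF (THF, 0 °C) removes the silyl group to give 7, where the route is rejoined.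

**Further compounds**
F1 | step 7 | racemic 2-(7-hydroxy-2,2-dimethyl-2H-chromen-6-yl)-7-methoxy-5-(methoxymethoxy)-8-(3-methylbut-2-en-1-yl)-2,3-dihydro-4H-chromen-4-one | COc1cc(OCOC)c2c(c1CC=C(C)C)OC(c1cc3c(cc1O)OC(C)(C)C=C3)CC2=O
F2 | step 7 | (2R,4R)-2-(7-hydroxy-2,2-dimethyl-2H-chromen-6-yl)-7-methoxy-5-(methoxymethoxy)-8-(3-methylbut-2-en-1-yl)-3,4-dihydro-2H-chromen-4-ol (cis) | COc1cc(OCOC)c2c(c1CC=C(C)C)O[C@@H](c1cc3c(cc1O)OC(C)(C)C=C3)C[C@H]2O
F3 | step 5 | 8,8-dimethyl-2H,8H-pyrano[3,2-g]chromen-2-ol | CC1(C)C=Cc2cc3C=CC(O)Oc3cc2O1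
F4 | step 5 | (Z)-3-(7-hydroxy-2,2-dimethyl-2H-chromen-6-yl)-1-[4-methoxy-6-(methoxymethoxy)-3-(3-methylbut-2-en-1-yl)-2-(oxan-2-yloxy)phenyl]prop-2-en-1-ol | Oc1cc2OC(C)(C)C=Cc2cc1/C=C\C(O)c1c(OCOC)cc(OC)c(CC=C(C)C)c1OC1CCCCO1
F5 | step 5 | (Z)-3-(7-hydroxy-2,2-dimethyl-2H-chromen-6-yl)-1-[4-methoxy-6-(methoxymethoxy)-3-(3-methylbut-2-en-1-yl)-2-(oxan-2-yloxy)phenyl]prop-2-en-1-one | Oc1cc2OC(C)(C)C=Cc2cc1/C=C\C(=O)c1c(OCOC)cc(OC)c(CC=C(C)C)c1OC1CCCCO1
F6 | step 3 | 2-[3-methoxy-5-(oxan-2-yloxy)phenyl]-4,4,5,5-tetramethyl-1,3,2-dioxaborolane | COc1cc(B2OC(C)(C)C(C)(C)O2)cc(OC2CCCCO2)c1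
F7 | step 3 | 3-methoxy-5-(oxan-2-yloxy)phenol | COc1cc(O)cc(OC2CCCCO2)c1
F8 | step 3 | [3-methoxy-5-(oxan-2-yloxy)phenoxy]tri(propan-2-yl)silane | COc1cc(O[Si](C(C)C)(C(C)C)C(C)C)cc(OC2CCCCO2)c1
F9 | step 3 | [2-methoxy-6-(oxan-2-yloxy)-4-(triisopropylsilyloxy)phenyl]lithium | [Li]c1c(OC)cc(O[Si](C(C)C)(C(C)C)C(C)C)cc1OC1CCCCO1
F10 | step 3 | [3-methoxy-4-(3-methylbut-2-en-1-yl)-5-(oxan-2-yloxy)phenoxy]tri(propan-2-yl)silane | COc1cc(O[Si](C(C)C)(C(C)C)C(C)C)cc(OC2CCCCO2)c1CC=C(C)C
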